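**Plan** (carbons numbered as in a verticillane: C1 = cyclohexene CH that carries the bridge; C2–C9 = bridge with C4=C20H2, C6–OAc and C7=C8(C19); C10 = ketone; C11=C12 = ring-fusion enone; C13, C14 = ring CH2; C15 = CMe2; C18 = ring CH–OAc; the target is 1R,6S,7E,9S,18R in this numbering)
1. Cuts, in order: the two acetates; C3–C4 (12-membered ring, alkylzinc with vinyl bromide); C9–C8 (α-alkenylation); C11=C12 together with C13–C14 (key event); C9–C18 (aldol).
2. Enabling feature: C14–C1–C15–C11 of ring A, with the gem-dimethyl carbon C15, the acyl carbon C10 on C11 and C2–C3 on C1, is the cyclobutane of cis-pinonic acid with its C11–C14 bond still closed; C12 and C13 are an alkyne to be inserted into that bond.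
3. Forward: (+)-α-pinene → pinonic acid → 1-acylcyclobutene; an aldol adds C18–C12≡C13; photocycloaddition and electrocyclic opening close the cyclopentenone (C11–C12) and expand the four-membered ring to ring A (C13–C14) at once; then C9 alkenylation with the C4–C8 fragment, closure of the 12-membered ring and acetylation.
4. Stereochemistry: C1 from (+)-α-pinene; C18 from a reagent-controlled boron aldol; C9 by kinetic protonation anti to the C18 silyl ether, then held by the bridge; C6 by Noyori transfer hydrogenation; the 7E alkene by syn-hydrozirconation.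

Key step: step 7

Assumption: (−)-Ipc2BCl is taken to attack the aldehyde face that gives the (R)-carbinol at C18; if the facial sense is the opposite, (+)-Ipc2BCl is used instead.

Step 1
Reactants: 1 (1R,5R)-(+)-α-pinene
Product: 2 cis-pinonic acid, 2-[(1S,3S)-3-acetyl-2,2-dimethylcyclobutyl]acetic acid
Conditions: RuCl3·xH2O (2 mol %), NaIO4, MeCN/EtOAc/H2O, 0 °C → rt
Reagents that add atoms: sodium periodate [Na+].[O-]I(=O)(=O)=O; water O
Why: RuO4-mediated oxidative cleavage of the trisubstituted alkene should give the methyl ketone and the acid while the cyclobutane and its two cis-disposed stereocenters (the later C1 among them) stay untouched.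

Step 2
Reactants: 2 cis-pinonic acid
Product: 3 1-[(1S,3S)-3-(2-hydroxyethyl)-2,2-dimethylcyclobutyl]ethan-1-one
Conditions: BH3·THF (1.05 equiv), THF, −15 → 0 °C; MeOH
Reagents that add atoms: none
Why: Borane reduction of a carboxylic acid (through the acyloxyborane) is faster than reduction of a ketone, so one equivalent in the cold should reduce the acid chemoselectively.

Step 3
Reactants: 3 keto alcohol
Product: 4 1-[(1S,3S)-3-(2-bromoethyl)-2,2-dimethylcyclobutyl]ethan-1-one
Conditions: CBr4, PPh3, CH2Cl2, 0 °C
Reagents that add atoms: tetrabromomethane BrC(Br)(Br)Br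
Why: The Appel reaction converts the primary alcohol into the bromide under neutral conditions that leave the ketone and the ring stereocenters alone; the bromide is the later handle for C3.

Step 4
Reactants: 4 bromo ketone
Product: 6 1-[(3R)-3-(2-bromoethyl)-4,4-dimethylcyclobut-1-en-1-yl]ethan-1-one, via tertiary α-bromo ketone 5 (not isolated)
Conditions: PhNMe3Br3, THF, 0 °C → rt; then DBU, 0 °C → rt
Reagents that add atoms: none
Why: Acid-catalysed α-bromination through the more substituted enol puts bromine on the acyl-bearing ring carbon, and the only β-hydrogens are on the ring CH2 (C14), so E2 dehydrobromination can give only the C11=C14 cyclobutene enone; the C1 stereocenter is not involved.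

Step 5
Reactants: 6 cyclobutenyl methyl ketone; 7 3-(trimethylsilyl)prop-2-ynal
Product: 9 (3R)-1-[(3R)-3-(2-bromoethyl)-4,4-dimethylcyclobut-1-en-1-yl]-3-hydroxypent-4-yn-1-one, via C-silylated aldol 8 (not isolated)
Conditions: (−)-Ipc2BCl, Et3N, Et2O, 0 °C; 7, −78 → −20 °C; H2O2, MeOH, pH 7 buffer; then AgNO3 (0.2 equiv), MeOH/H2O/CH2Cl2, rt
Reagents that add atoms: none
Why: A boron aldol of the kinetically formed methyl-ketone enolate (C9) adds the C18–C12≡C13 unit, with the C18 carbinol set by the chiral isopinocampheyl ligands on boron (reagent control, C1 being remote); silver-catalysed protodesilylation then frees the terminal alkyne without base.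

Step 6
Reactants: 9 aldol
Product: 10 (3R)-1-[(3R)-3-(2-bromoethyl)-4,4-dimethylcyclobut-1-en-1-yl]-3-[(tert-butyldimethylsilyl)oxy]pent-4-yn-1-one
Conditions: TBSOTf, 2,6-lutidine, CH2Cl2, −78 °C
Reagents that add atoms: tert-butyldimethylsilyl triflate CC(C)(C)[Si](C)(C)OS(=O)(=O)C(F)(F)F
Why: Silylation of the secondary carbinol under non-enolizing conditions blocks retro-aldol and provides the bulky group that later directs protonation at C9.

Step 7
Reactants: 10 acylcyclobutene with tethered alkyne
Product: 12 (3R,6R)-6-(2-bromoethyl)-3-[(tert-butyldimethylsilyl)oxy]-7,7-dimethyl-2,3,6,7-tetrahydro-1H-inden-1-one, via bicyclo[2.2.0]hexene photoadduct 11 (not isolated)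
Conditions: hν (366 nm), CH2Cl2 (5 mM, degassed), −40 °C; then PhMe, 100 °C, dark
Reagents that add atoms: none
Why: Proposed new method: n→π* excitation and intersystem crossing give the triplet of the cyclobutenyl ketone, which cannot relax by twisting; its α-carbon C11 bonds to the proximal alkyne carbon C12 (1,5-closure, 5-exo-dig radical mode, which closes the cyclopentanone), the 1,4-biradical collapses by C13–C14 bonding to the bicyclo[2.2.0]hex-2-ene 11, and on warming the strained central C11–C14 bond opens electrocyclically, so that the alkyne ends up inserted into the old cyclobutene double bond and the four-membered ring becomes the cyclohexa-1,3-diene of ring A (formed by two-carbon ring expansion, not by a separate closure). The closest known reaction types are the intramolecular enone–alkyne [2+2] photocycloaddition of 1,6-enyn-3-ones, which gives straight adducts, and the thermal isomerization of bicyclo[2.2.0]hex-2-enes to cyclohexa-1,3-dienes; their combination on a 1-acylcyclobutene is the untested part. No new stereocenter survives, since C11 and C14 return to sp2, and C1 and C18 are spectators under neutral photochemical and thermal conditions. The selectivity needed is regiochemical (C12 to C11, C13 to C14) and is enforced by the three-atom tether C10–C9–C18; chemoselectivity rests on the absence of any other alkene (the bridge carbons are therefore added later) and on cold photolysis, in which the non-conjugated photoadduct, transparent at 366 nm, accumulates before the dienone chromophore is released in the dark.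

Step 8
Reactants: 12 dienone
Product: 13 (3R,6S)-6-(2-bromoethyl)-3-[(tert-butyldimethylsilyl)oxy]-7,7-dimethyl-2,3,4,5,6,7-hexahydro-1H-inden-1-one
Conditions: H2 (1 atm), RhCl(PPh3)3 (5 mol %), PhMe, rt
Reagents that add atoms: none
Why: Homogeneous hydrogenation with this rhodium catalyst reduces the cis-disubstituted C13=C14 alkene and should leave the tetrasubstituted enone alkene, the alkyl bromide and the silyl ether untouched.

Step 9
Reactants: 13 bicyclic enone
Product: 14 2-bromo derivative of 13 (bromine on C9, both epimers)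
Conditions: LiN(SiMe3)2, THF, −78 °C; NBS, −78 °C; NH4Cl (aq)
Reagents that add atoms: N-bromosuccinimide O=C1CCC(=O)N1Br
Why: Kinetic α′-deprotonation of the enone at C9 (its only α-CH2) and bromination of the enolate in the cold, before the β-silyloxy group can be lost, give the α-bromo ketone; its configuration at C9 is irrelevant because the next step passes through a radical.

Step 10
Reactants: 15 but-2-ynal; 16 2,3-dibromoprop-1-ene
Product: 17 rac-2-bromohept-1-en-5-yn-4-ol
Conditions: In powder, THF/H2O (1:1), rt
Reagents that add atoms: none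
Why: The indium-mediated Barbier allylation uses only the allylic C–Br bond and adds 1,2 to the ynal, giving the 2-bromoallyl carbinol (C4, C5, C20 joined to C6–C8, C19) with the vinyl bromide intact; the racemic carbinol is erased in the next step.

Step 11
Reactants: 17 racemic carbinol
Product: 18 2-bromohept-1-en-5-yn-4-one
Conditions: Dess–Martin periodinane, NaHCO3, CH2Cl2, 0 °C
Reagents that add atoms: none
Why: Buffered Dess–Martin oxidation gives the ynone without moving the β,γ double bond into conjugation; the ketone is used at once.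

Step 12
Reactants: 18 ynone
Product: 19 (4S)-2-bromohept-1-en-5-yn-4-ol
Conditions: RuCl(p-cymene)[(S,S)-TsDPEN] (1 mol %), KOH (1 mol %), i-PrOH, rt
Reagents that add atoms: none
Why: Noyori asymmetric transfer hydrogenation of an alkynyl ketone, in which the alkyne takes the place of the aryl group in the CH/π transition state, should give the (S)-propargylic alcohol (the later C6) under catalyst control without touching the alkyne or the vinyl bromide.

Step 13
Reactants: 19 (S)-carbinol
Product: 20 tert-butyl{[(4S)-2-bromohept-1-en-5-yn-4-yl]oxy}dimethylsilane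
Conditions: TBSCl, imidazole, DMF, rt
Reagents that add atoms: tert-butyldimethylsilyl chloride CC(C)(C)[Si](C)(C)Cl
Why: Standard silylation protects the C6 carbinol for the organometallic steps and adds the steric bulk that steers zirconium to the methyl-bearing alkyne carbon.

Step 14
Reactants: 20 alkyne fragment; 14 α-bromo ketone
Product: 22 (2R,3R,6S)-2-[(2E,4S)-6-bromo-4-[(tert-butyldimethylsilyl)oxy]hepta-2,6-dien-2-yl]-6-(2-bromoethyl)-3-[(tert-butyldimethylsilyl)oxy]-7,7-dimethyl-2,3,4,5,6,7-hexahydro-1H-inden-1-one, via alkenylzirconocene chloride 21 (not isolated)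
Conditions: 20, Cp2Zr(H)Cl, THF, rt; then 14, NiCl2·glyme (5 mol %), 2,2′-isopropylidenebis[(4S)-4-phenyl-2-oxazoline] (6 mol %), DME/THF, 10 °C
Reagents that add atoms: none
Why: syn-Hydrozirconation places zirconium on the less hindered, methyl-bearing alkyne carbon (C8) and fixes the 7E geometry, and the nickel-catalysed stereoconvergent alkenylation of the α-bromo ketone (through the C9 α-keto radical) forms C9–C8 without base, with the alkenyl group expected anti to the C18 silyl ether (C9 epimer of the target series); any cis isomer formed is equally usable in step 15.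

Step 15
Reactants: 22 trans-alkenyl ketone
Product: 24 (2S,3R,6S)-2-[(2E,4S)-6-bromo-4-[(tert-butyldimethylsilyl)oxy]hepta-2,6-dien-2-yl]-6-(2-bromoethyl)-3-[(tert-butyldimethylsilyl)oxy]-7,7-dimethyl-2,3,4,5,6,7-hexahydro-1H-inden-1-one, via lithium dienolate 23 (not isolated)
Conditions: LiN(SiMe3)2 (1.05 equiv), THF, −78 °C, 10 min; AcOH, THF, −78 °C
Reagents that add atoms: none
Why: Deprotonation at C9 and kinetic α-protonation of the dienolate from the face opposite the C18 silyl ether should give the β,γ-unsaturated ketone with the alkenyl group cis to the silyl ether, which is the C9 configuration of the target and the only one that can bridge to C1.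

Step 16
Reactants: 24 cis-alkenyl ketone
Product: 26 bis(tert-butyldimethylsilyl) ether of diol 27 (12-membered ring closed between C3 and C4), via alkylzinc bromide 25 (not isolated)
Conditions: Zn dust (activated), LiCl, THF, 45 °C; then dilution to 2 mM (THF/NMP), Pd2(dba)3 (5 mol %), SPhos (12 mol %), 45 °C
Reagents that add atoms: none
Why: Zinc insertion into the primary C3–Br bond tolerates the ketone, the silyl ethers and the vinyl bromide, and intramolecular Negishi sp3–sp2 coupling with the 2-bromoalkene at high dilution closes the 12-membered ring with the exocyclic methylene in place; no base is present, so C9 and the β,γ-alkene are not disturbed.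

Step 17
Reactants: 26 bis-silyl ether
Product: 27 diol (target with OH at C6 and C18)
Conditions: HF·pyridine, pyridine, THF, 0 °C → rt
Reagents that add atoms: none
Why: Buffered acidic fluoride cleaves both secondary silyl ethers without the basic conditions that could epimerize C9, conjugate the C7=C8 alkene or eliminate the β-hydroxy ketone.

Step 18
Reactants: 27 diol
Product: 28 target CNP0121312.1 (6,18-diacetate)
Conditions: Ac2O, pyridine, DMAP (cat.), CH2Cl2, 0 °C → rt
Reagents that add atoms: acetic anhydride CC(=O)OC(C)=O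
Why: Acylation of both secondary allylic alcohols proceeds with retention at C6 and C18; elimination of the C18 acetate would need an antiaromatic cyclopentadienone and is not expected.

**Compound list**
1 | (1R,5R)-(+)-α-pinene | CC1=CC[C@@H]2C[C@H]1C2(C)C | starting material
2 | cis-pinonic acid, 2-[(1S,3S)-3-acetyl-2,2-dimethylcyclobutyl]acetic acid | CC(=O)[C@H]1C[C@@H](CC(=O)O)C1(C)C | intermediate
3 | 1-[(1S,3S)-3-(2-hydroxyethyl)-2,2-dimethylcyclobutyl]ethan-1-one | CC(=O)[C@H]1C[C@@H](CCO)C1(C)C | intermediate
4 | 1-[(1S,3S)-3-(2-bromoethyl)-2,2-dimethylcyclobutyl]ethan-1-one | CC(=O)[C@H]1C[C@@H](CCBr)C1(C)C | intermediate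
5 | tertiary α-bromo ketone: 4 brominated at the acetyl-bearing ring carbon (both epimers there; the other ring CH as in 4) | CC(=O)C1(Br)C[C@@H](CCBr)C1(C)C | intermediate
6 | 1-[(3R)-3-(2-bromoethyl)-4,4-dimethylcyclobut-1-en-1-yl]ethan-1-one | CC(=O)C1=C[C@@H](CCBr)C1(C)C | intermediate
7 | 3-(trimethylsilyl)prop-2-ynal | C[Si](C)(C)C#CC=O | starting material
8 | (3R)-1-[(3R)-3-(2-bromoethyl)-4,4-dimethylcyclobut-1-en-1-yl]-3-hydroxy-5-(trimethylsilyl)pent-4-yn-1-one | C[Si](C)(C)C#C[C@H](O)CC(=O)C1=C[C@@H](CCBr)C1(C)C | intermediate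
9 | (3R)-1-[(3R)-3-(2-bromoethyl)-4,4-dimethylcyclobut-1-en-1-yl]-3-hydroxypent-4-yn-1-one | C#C[C@H](O)CC(=O)C1=C[C@@H](CCBr)C1(C)C | intermediate
10 | (3R)-1-[(3R)-3-(2-bromoethyl)-4,4-dimethylcyclobut-1-en-1-yl]-3-[(tert-butyldimethylsilyl)oxy]pent-4-yn-1-one | C#C[C@H](O[Si](C)(C)C(C)(C)C)CC(=O)C1=C[C@@H](CCBr)C1(C)C | intermediate
11 | tricyclic photoadduct: cyclopentanone (C10, C9, C18, C12, C11) fused to a bicyclo[2.2.0]hex-2-ene (cyclobutene C11–C12=C13–C14 on the old cyclobutane C11–C14–C1–C15); C1 and C18 as in 10, the two new ring-fusion carbons cis and otherwise undefined | O=C1C[C@@H](O[Si](C)(C)C(C)(C)C)C2=CC3[C@@H](CCBr)C(C)(C)C123 | intermediate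
12 | (3R,6R)-6-(2-bromoethyl)-3-[(tert-butyldimethylsilyl)oxy]-7,7-dimethyl-2,3,6,7-tetrahydro-1H-inden-1-one | O=C1C[C@@H](O[Si](C)(C)C(C)(C)C)C2=C1C(C)(C)[C@H](CCBr)C=C2 | intermediate
13 | (3R,6S)-6-(2-bromoethyl)-3-[(tert-butyldimethylsilyl)oxy]-7,7-dimethyl-2,3,4,5,6,7-hexahydro-1H-inden-1-one | O=C1C[C@@H](O[Si](C)(C)C(C)(C)C)C2=C1C(C)(C)[C@H](CCBr)CC2 | intermediate
14 | 2-bromo derivative of 13 (both C2 epimers; other centers as in 13) | O=C1C(Br)[C@@H](O[Si](C)(C)C(C)(C)C)C2=C1C(C)(C)[C@H](CCBr)CC2 | intermediate
15 | but-2-ynal | CC#CC=O | starting material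
16 | 2,3-dibromoprop-1-ene | C=C(Br)CBr | starting material
17 | rac-2-bromohept-1-en-5-yn-4-ol | C=C(Br)CC(O)C#CC | intermediate
18 | 2-bromohept-1-en-5-yn-4-one | C=C(Br)CC(=O)C#CC | intermediate
19 | (4S)-2-bromohept-1-en-5-yn-4-ol | C=C(Br)C[C@H](O)C#CC | intermediate
20 | tert-butyl{[(4S)-2-bromohept-1-en-5-yn-4-yl]oxy}dimethylsilane | C=C(Br)C[C@H](O[Si](C)(C)C(C)(C)C)C#CC | intermediate
21 | chlorobis(cyclopentadienyl)[(2E,4S)-6-bromo-4-[(tert-butyldimethylsilyl)oxy]hepta-2,6-dien-2-yl]zirconium | C=C(Br)C[C@H](O[Si](C)(C)C(C)(C)C)/C=C(\C)[Zr](Cl)(C1C=CC=C1)C1C=CC=C1 | intermediate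
22 | (2R,3R,6S)-2-[(2E,4S)-6-bromo-4-[(tert-butyldimethylsilyl)oxy]hepta-2,6-dien-2-yl]-6-(2-bromoethyl)-3-[(tert-butyldimethylsilyl)oxy]-7,7-dimethyl-2,3,4,5,6,7-hexahydro-1H-inden-1-one (alkenyl group trans to the ring silyl ether) | O=C1[C@H](/C(C)=C/[C@@H](O[Si](C)(C)C(C)(C)C)CC(Br)=C)[C@@H](O[Si](C)(C)C(C)(C)C)C2=C1C(C)(C)[C@H](CCBr)CC2 | intermediate
23 | lithium dienolate of 22 (C10–OLi, C9=C10; other centers as in 22) | [Li]OC1=C(/C(C)=C/[C@@H](O[Si](C)(C)C(C)(C)C)CC(Br)=C)[C@@H](O[Si](C)(C)C(C)(C)C)C2=C1C(C)(C)[C@H](CCBr)CC2 | intermediate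
24 | (2S,3R,6S)-2-[(2E,4S)-6-bromo-4-[(tert-butyldimethylsilyl)oxy]hepta-2,6-dien-2-yl]-6-(2-bromoethyl)-3-[(tert-butyldimethylsilyl)oxy]-7,7-dimethyl-2,3,4,5,6,7-hexahydro-1H-inden-1-one (alkenyl group cis to the ring silyl ether) | O=C1[C@@H](/C(C)=C/[C@@H](O[Si](C)(C)C(C)(C)C)CC(Br)=C)[C@@H](O[Si](C)(C)C(C)(C)C)C2=C1C(C)(C)[C@H](CCBr)CC2 | intermediate
25 | alkylzinc bromide of 24 (CH2CH2ZnBr in place of CH2CH2Br) | O=C1[C@@H](/C(C)=C/[C@@H](O[Si](C)(C)C(C)(C)C)CC(Br)=C)[C@@H](O[Si](C)(C)C(C)(C)C)C2=C1C(C)(C)[C@H](CC[Zn]Br)CC2 | intermediate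
26 | 6,18-bis(tert-butyldimethylsilyl) ether of diol 27 (1R,6S,7E,9S,18R) | C=C1CC[C@@H]2CCC3=C(C(=O)[C@@H](/C(C)=C/[C@@H](O[Si](C)(C)C(C)(C)C)C1)[C@H]3O[Si](C)(C)C(C)(C)C)C2(C)C | intermediate
27 | 6,18-diol of the target skeleton (1R,6S,7E,9S,18R) | C=C1CC[C@@H]2CCC3=C(C(=O)[C@@H](/C(C)=C/[C@@H](O)C1)[C@H]3O)C2(C)C | intermediate
28 | CNP0121312.1, the 6,18-diacetate (1R,6S,7E,9S,18R in the numbering of the plan) | C=C1CC[C@@H]2CCC3=C(C(=O)[C@@H](/C(C)=C/[C@@H](OC(C)=O)C1)[C@H]3OC(C)=O)C2(C)C | target

**Totals and risks**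

Total step count: 18. Longest linear sequence: 14 steps (steps 1–9 and 14–18); the fragment branch is steps 10–13.

Step 7 (bears the label). The triplet may be lost to unproductive decay or hydrogen abstraction instead of adding to the alkyne, the photoadduct may resist ring-opening, or the dienone may be photolysed further if it forms under the lamp. The fallback uses known chemistry and sets out from 10. Luche reduction (NaBH4, CeCl3·7H2O, MeOH, −78 °C) would give the cyclobutenyl carbinol F1. Tandem ring-opening/ring-closing enyne metathesis (second-generation Grubbs catalyst, ethylene, CH2Cl2, 40 °C) would insert the alkyne into the cyclobutene double bond and give the bicyclic dienol F2. Dess–Martin oxidation of F2 comes back to the route at 12.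

Step 16. Intermolecular coupling to oligomers may outrun closure of the bridged 12-membered ring, or the alkylzinc may be protonated or lose hydride at palladium before it couples. The fallback sets out from 24 and changes the carbon nucleophile to an alkylborane made from an alkene. Sodium benzeneselenolate would displace the primary bromide to give the selenide F5. Oxidation with H2O2 and selenoxide syn-elimination would give the vinyl compound F6. Hydroboration with 9-BBN would give the B-alkyl-9-BBN F7, and intramolecular B-alkyl Suzuki–Miyaura coupling (PdCl2(dppf), AsPh3, Cs2CO3, THF/DMF/H2O, high dilution) comes back to the route at 26.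

Step 14. Reduction or elimination of the α-bromo ketone may outpace capture of the hindered α-keto radical by the nickel–alkenyl species. The fallback sets out from 13 and forms the C9–C8 bond by a 1,2-shift on boron instead. Detrifluoroacetylative diazo transfer (LiN(SiMe3)2, CF3CO2CH2CF3, −78 °C; then MsN3, Et3N, MeCN) would give the α-diazo ketone F3. Alkyne 20, after hydrozirconation and transmetallation with B-chloro-9-BBN, would give the B-alkenyl-9-BBN F4. The Hooz reaction of F3 with F4 (alkenyl migration with loss of N2, then protonation of the boron enolate anti to the silyl ether) comes back to the route at 24 and bypasses 22 and step 15.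

Further compounds
F1 | step 7 | (3R)-1-[(3R)-3-(2-bromoethyl)-4,4-dimethylcyclobut-1-en-1-yl]-3-[(tert-butyldimethylsilyl)oxy]pent-4-yn-1-ol (both C1 carbinol epimers) | C#C[C@H](O[Si](C)(C)C(C)(C)C)CC(O)C1=C[C@@H](CCBr)C1(C)C
F2 | step 7 | (3R,6R)-6-(2-bromoethyl)-3-[(tert-butyldimethylsilyl)oxy]-7,7-dimethyl-2,3,6,7-tetrahydro-1H-inden-1-ol (both C1 carbinol epimers) | OC1C[C@@H](O[Si](C)(C)C(C)(C)C)C2=C1C(C)(C)[C@H](CCBr)C=C2
F3 | step 14 | 2-diazo derivative of 13 (diazo group on C9) | O=C1C(=[N+]=[N-])[C@@H](O[Si](C)(C)C(C)(C)C)C2=C1C(C)(C)[C@H](CCBr)CC2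
F4 | step 14 | 9-[(2Z,4S)-6-bromo-4-[(tert-butyldimethylsilyl)oxy]hepta-2,6-dien-2-yl]-9-borabicyclo[3.3.1]nonane | C=C(Br)C[C@H](O[Si](C)(C)C(C)(C)C)/C=C(\C)B1C2CCCC1CCC2
F5 | step 16 | phenyl selenide of 24 (CH2CH2SePh in place of CH2CH2Br) | O=C1[C@@H](/C(C)=C/[C@@H](O[Si](C)(C)C(C)(C)C)CC(Br)=C)[C@@H](O[Si](C)(C)C(C)(C)C)C2=C1C(C)(C)[C@H](CC[Se]c3ccccc3)CC2
F6 | step 16 | vinyl compound from 24 (CH=CH2 on C1 in place of CH2CH2Br) | O=C1[C@@H](/C(C)=C/[C@@H](O[Si](C)(C)C(C)(C)C)CC(Br)=C)[C@@H](O[Si](C)(C)C(C)(C)C)C2=C1C(C)(C)[C@H](C=C)CC2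
F7 | step 16 | B-alkyl-9-BBN from F6 (CH2CH2–9-BBN on C1) | O=C1[C@@H](/C(C)=C/[C@@H](O[Si](C)(C)C(C)(C)C)CC(Br)=C)[C@@H](O[Si](C)(C)C(C)(C)C)C2=C1C(C)(C)[C@H](CCB3C4CCCC3CCC4)CC2
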